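**Route outline**

- Retrosynthesis: the naphthol is masked as a silyl ether and the C1 carbinol is taken back to a ketone. Then two C–C bonds are cut in one operation: C4–C4' between the tetralin and the naphthalene, and C2–C3 inside the saturated ring B.
- This leaves an α-bromoacetophenone carrying an ortho vinyl group (ring A, the anisole ring) and a 4-silyloxy-5-methoxy-1-naphthylboronic acid. Both go back to bought arenes through a vinyl–aryl bond, a C–Br bond and a C–B bond.
- Forward: ring A and the naphthalene are bought intact. Ring B (C1, C2, C3, C4, C4a, C8a) is the only ring made; it closes at C2–C3 in the same step that attaches the naphthyl group to C4.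
- Enabling feature: ring B carries at one end an oxygenated carbon C1 that can be a ketone, and at the other end of the C2–C3 bridge the doubly benzylic methine C4, which sits next to the C5 methoxy group and is bonded to C4' of the naphthol. A radical at C2 beside the C1 carbonyl can therefore reach the CH2 end (C3) of a vinyl group on C4a, and the ring closure places the new radical on C4, the carbon that must receive the naphthyl group.
- Stereochemistry: C4 (S) comes from the chiral bisoxazoline on copper in the ring-closing arylation. C1 (S) comes from a Corey–Bakshi–Shibata reduction of the C1 ketone, which gives the cis alcohol.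

Key step: step 8

Assumption: the sense of induction of a bisoxazoline on a ring-held benzylic radical cannot be assigned with certainty, so the (S,S) ligand is written in step 8 and its antipode would be used if a test run gave the 4R ketone; 8-methoxynaphthalen-1-ol is taken as purchasable.

**Route**

Step 1
Reactants: 1 1-(2-hydroxy-3-methoxyphenyl)ethanone
Product: 2 2-acetyl-6-methoxyphenyl trifluoromethanesulfonate
Conditions: Tf2O, pyridine, CH2Cl2, 0 °C to rt
Reagents that add atoms: trifluoromethanesulfonic anhydride, O=S(=O)(OS(=O)(=O)C(F)(F)F)C(F)(F)F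
Why: O-sulfonylation of the phenol (aryl triflate formation) turns the hydroxyl into a cross-coupling leaving group, and the methyl ketone is not enolised by pyridine at this temperature.

Step 2
Reactants: 2 2-acetyl-6-methoxyphenyl trifluoromethanesulfonate; 3 potassium vinyltrifluoroborate
Product: 4 1-(3-methoxy-2-vinylphenyl)ethanone
Conditions: PdCl2(dppf) (5 mol%), K2CO3, 1,4-dioxane/H2O, 85 °C
Reagents that add atoms: none
Why: Suzuki–Miyaura vinylation, in which oxidative addition of zerovalent palladium into the aryl triflate is helped by the ortho acetyl group and the trifluoroborate transmetalates after hydrolysis in the aqueous base.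

Step 3
Reactants: 4 1-(3-methoxy-2-vinylphenyl)ethanone
Product: 5 trimethyl{[1-(3-methoxy-2-vinylphenyl)vinyl]oxy}silane
Conditions: TMSOTf, Et3N, CH2Cl2, 0 °C; used crude
Reagents that add atoms: trimethylsilyl trifluoromethanesulfonate, C[Si](C)(C)OS(=O)(=O)C(F)(F)F
Why: Silyl enol ether formation by soft enolisation of a methyl ketone can give only one enol ether and leaves the styrene untouched.

Step 4
Reactants: 5 trimethyl{[1-(3-methoxy-2-vinylphenyl)vinyl]oxy}silane
Product: 6 2-bromo-1-(3-methoxy-2-vinylphenyl)ethanone
Conditions: NBS, THF, −78 to 0 °C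
Reagents that add atoms: N-bromosuccinimide, O=C1CCC(=O)N1Br
Why: Electrophilic α-bromination of a silyl enol ether is much faster than attack of NBS on the styrene or the anisole ring, so one bromine goes to the former methyl carbon without the over-bromination of a direct ketone bromination.

Step 5
Reactants: 7 8-methoxynaphthalen-1-ol
Product: 8 4-bromo-8-methoxynaphthalen-1-ol
Conditions: NBS (1.0 equiv), MeCN, −20 to 0 °C, dark
Reagents that add atoms: N-bromosuccinimide, O=C1CCC(=O)N1Br
Why: In this electrophilic aromatic substitution the free hydroxyl is the strongest donor and should direct NBS in acetonitrile to its para position C4, in preference to the ortho position C2 and to the positions activated only by the methoxy group.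

Step 6
Reactants: 8 4-bromo-8-methoxynaphthalen-1-ol
Product: 9 (4-bromo-8-methoxynaphthalen-1-yl)oxy-triisopropylsilane
Conditions: TIPSOTf, 2,6-lutidine, CH2Cl2, 0 °C to rt
Reagents that add atoms: triisopropylsilyl trifluoromethanesulfonate, CC(C)[Si](C(C)C)(C(C)C)OS(=O)(=O)C(F)(F)F
Why: O-Silylation with the silyl triflate overcomes the peri hindrance and the hydrogen bond to the methoxy group, and the bulky silyl ether masks the acidic naphthol through the lithiation and the copper step.

Step 7
Reactants: 9 (4-bromo-8-methoxynaphthalen-1-yl)oxy-triisopropylsilane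
Product: 12 [5-methoxy-4-(triisopropylsilyloxy)naphthalen-1-yl]boronic acid, via aryllithium 10 (not isolated), via lithium aryltriisopropoxyborate 11 (not isolated)
Conditions: n-BuLi, THF, −78 °C; B(OiPr)3, −78 °C to rt; 0.5 M HCl, 0 °C, brief
Reagents that add atoms: triisopropyl borate, CC(C)OB(OC(C)C)OC(C)C; water, O
Why: Bromine–lithium exchange followed by electrophilic borylation is reliable here because the lithium sits para to the silyl ether, so no silyl migration is possible, and the borate is hydrolysed to the boronic acid under mild acid.

Step 8
Reactants: 6 2-bromo-1-(3-methoxy-2-vinylphenyl)ethanone; 12 [5-methoxy-4-(triisopropylsilyloxy)naphthalen-1-yl]boronic acid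
Product: 15 (4S)-5-methoxy-4-[5-methoxy-4-(triisopropylsilyloxy)naphthalen-1-yl]-3,4-dihydronaphthalen-1(2H)-one, via α-keto radical 13 (not isolated), via cyclised benzylic radical 14 (not isolated)
Conditions: Cu(CH3CN)4PF6 (10 mol%), (S,S)-Ph-Box [2,2'-(propane-2,2-diyl)bis((4S)-4-phenyl-4,5-dihydrooxazole)] (12 mol%), Li2CO3, CH2Cl2/DMF, 0 °C to rt, slow addition of 6 at high dilution
Reagents that add atoms: none
Why: Proposed new method: the aryl copper complex formed from monovalent copper, the bisoxazoline and boronic acid 12 abstracts bromine from 6 to give the electrophilic α-keto radical 13, whose C2 adds to the CH2 terminus C3 of the ortho vinyl group and so closes ring B in a 6-endo-trig radical cyclisation, leaving radical 14 at C4. Radical 14 is captured by the chiral divalent aryl copper species and reductive elimination from the trivalent copper intermediate forms the C4–C4' bond, so C4 (S) is set by the ligand, which differentiates the faces of a planar, ring-held radical flanked by the C5 methoxy group on one side and C3 on the other. The closest known reaction type is the enantioselective copper/bisoxazoline radical-relay carboarylation of vinylarenes, in which a benzylic radical made by radical addition to a styrene is arylated by an arylboronic acid; the intramolecular, ring-forming radical addition is the new element. The step needs 6-endo rather than 5-exo closure, secured by the benzylic, methoxy-stabilised radical that only the 6-endo mode produces, by the strain of the alternative indanone transition state and by the polarity match between the α-keto radical and the styrene terminus. It also needs cyclisation to outrun arylation of 13, which the unimolecular ring closure should win at low copper concentration, and a C4 bromide formed by atom transfer is reopened by monovalent copper to 14 and is therefore not a dead end.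

Step 9
Reactants: 15 (4S)-5-methoxy-4-[5-methoxy-4-(triisopropylsilyloxy)naphthalen-1-yl]-3,4-dihydronaphthalen-1(2H)-one
Product: 16 (1S,4S)-5-methoxy-4-[5-methoxy-4-(triisopropylsilyloxy)naphthalen-1-yl]-1,2,3,4-tetrahydronaphthalen-1-ol
Conditions: (R)-Me-CBS oxazaborolidine (20 mol%), BH3·THF, THF, −20 °C; MeOH quench
Reagents that add atoms: none
Why: In this Corey–Bakshi–Shibata reduction the (R)-oxazaborolidine treats the aryl side of the tetralone as the large group and delivers hydride to the face that gives the 1S alcohol, cis to the C4 naphthyl group, and hydride entry anti to the pseudoaxial naphthyl group leads to the same isomer, so any substrate bias should reinforce the catalyst.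

Step 10
Reactants: 16 (1S,4S)-5-methoxy-4-[5-methoxy-4-(triisopropylsilyloxy)naphthalen-1-yl]-1,2,3,4-tetrahydronaphthalen-1-ol
Product: 17 (1S,4S)-4-(4-hydroxy-5-methoxynaphthalen-1-yl)-5-methoxy-1,2,3,4-tetrahydronaphthalen-1-ol
Conditions: Bu4NF, AcOH, THF, 0 °C, under argon
Reagents that add atoms: none
Why: Fluoride-mediated desilylation cleaves the aryl O–Si bond, and the acetic acid buffer keeps the electron-rich naphthol protonated and leaves the benzylic alcohol, both methyl ethers and both stereocentres untouched.

**Compound list**

1 | 1-(2-hydroxy-3-methoxyphenyl)ethanone | CC(=O)c1cccc(OC)c1O | starting material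
2 | 2-acetyl-6-methoxyphenyl trifluoromethanesulfonate | CC(=O)c1cccc(OC)c1OS(=O)(=O)C(F)(F)F | intermediate
3 | potassium vinyltrifluoroborate | C=C[B-](F)(F)F.[K+] | starting material
4 | 1-(3-methoxy-2-vinylphenyl)ethanone | CC(=O)c1cccc(OC)c1C=C | intermediate
5 | trimethyl{[1-(3-methoxy-2-vinylphenyl)vinyl]oxy}silane | C=C(O[Si](C)(C)C)c1cccc(OC)c1C=C | intermediate
6 | 2-bromo-1-(3-methoxy-2-vinylphenyl)ethanone | O=C(CBr)c1cccc(OC)c1C=C | intermediate
7 | 8-methoxynaphthalen-1-ol | COc1cccc2cccc(O)c12 | starting material
8 | 4-bromo-8-methoxynaphthalen-1-ol | COc1cccc2c(Br)ccc(O)c12 | intermediate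
9 | (4-bromo-8-methoxynaphthalen-1-yl)oxy-triisopropylsilane | COc1cccc2c(Br)ccc(O[Si](C(C)C)(C(C)C)C(C)C)c12 | intermediate
10 | [5-methoxy-4-(triisopropylsilyloxy)naphthalen-1-yl]lithium | COc1cccc2c([Li])ccc(O[Si](C(C)C)(C(C)C)C(C)C)c12 | intermediate
11 | lithium triisopropoxy[5-methoxy-4-(triisopropylsilyloxy)naphthalen-1-yl]borate | [Li+].COc1cccc2c([B-](OC(C)C)(OC(C)C)OC(C)C)ccc(O[Si](C(C)C)(C(C)C)C(C)C)c12 | intermediate
12 | [5-methoxy-4-(triisopropylsilyloxy)naphthalen-1-yl]boronic acid | COc1cccc2c(B(O)O)ccc(O[Si](C(C)C)(C(C)C)C(C)C)c12 | intermediate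
13 | 2-(3-methoxy-2-vinylphenyl)-2-oxoethyl radical | [CH2]C(=O)c1cccc(OC)c1C=C | intermediate
14 | 8-methoxy-4-oxo-1,2,3,4-tetrahydronaphthalen-1-yl radical (C4 radical of 5-methoxy-1-tetralone) | COc1cccc2c1[CH]CCC2=O | intermediate
15 | (4S)-5-methoxy-4-[5-methoxy-4-(triisopropylsilyloxy)naphthalen-1-yl]-3,4-dihydronaphthalen-1(2H)-one | COc1cccc2c1[C@H](c1ccc(O[Si](C(C)C)(C(C)C)C(C)C)c3c(OC)cccc13)CCC2=O | intermediate
16 | (1S,4S)-5-methoxy-4-[5-methoxy-4-(triisopropylsilyloxy)naphthalen-1-yl]-1,2,3,4-tetrahydronaphthalen-1-ol | COc1cccc2c1[C@H](c1ccc(O[Si](C(C)C)(C(C)C)C(C)C)c3c(OC)cccc13)CC[C@@H]2O | intermediate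
17 | (1S,4S)-4-(4-hydroxy-5-methoxynaphthalen-1-yl)-5-methoxy-1,2,3,4-tetrahydronaphthalen-1-ol | COc1cccc2c1[C@H](c1ccc(O)c3c(OC)cccc13)CC[C@@H]2O | target

**Step count**

Total step count: 10. Longest linear sequence: 7 steps (steps 1, 2, 3, 4, 8, 9, 10).

**Steps most likely to fail**

Step 8. Possible failures are:
- arylation of radical 13 before it cyclises;
- reduction of 6 together with homocoupling of 12;
- oxidation of radical 14 to the cation, followed by loss of a C3 proton and aromatisation to a naphthol;
- slow transfer of the peri-hindered naphthyl group;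
- poor face selection at C4.

The fallback uses known chemistry, sets out from 6 and 9 and comes back at 15, and separates the two bond formations. Bromoketone 6 would be cyclised by copper-catalysed atom-transfer radical cyclisation (CuBr, tris(2-pyridylmethyl)amine, 1,2-dichloroethane, 60 °C). This uses the same 6-endo closure but ends by bromine transfer, giving racemic 4-bromo-5-methoxy-3,4-dihydronaphthalen-1(2H)-one F1. Bromide 9 would be converted with n-BuLi and then ZnCl2 (THF, −78 °C to rt) into [5-methoxy-4-(triisopropylsilyloxy)naphthalen-1-yl]zinc chloride F2. A stereoconvergent nickel-catalysed Negishi arylation of the racemic secondary benzylic bromide (NiBr2(dme), chiral bisoxazoline ligand, THF/DMA, −20 °C) would then join F1 and F2 to give 15. Both enantiomers of F1 pass through the same C4 radical, so the ligand on nickel sets C4.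

Step 7. Possible failures are protodeboronation of the electron-rich naphthylboronic acid, or loss of the silyl group, during the acidic hydrolysis of the borate. The fallback sets out from 9 and comes back at 12, and replaces the organolithium route by a palladium-catalysed one. Miyaura borylation of 9 (B2pin2, PdCl2(dppf), KOAc, 1,4-dioxane, 80 °C) would give 2-[5-methoxy-4-(triisopropylsilyloxy)naphthalen-1-yl]-4,4,5,5-tetramethyl-1,3,2-dioxaborolane F3, which can be purified on silica. Oxidative cleavage of the pinacol ester (NaIO4, NH4OAc, acetone/H2O, rt) would then release boronic acid 12 at near-neutral pH.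

Step 9. The possible failure is poor facial selectivity if the bias of the substrate opposes the (R)-oxazaborolidine. The fallback sets out from 15 and comes back at 16. The ketone would be reduced with the enantiomeric (S)-Me-CBS oxazaborolidine and BH3·THF, which in that case is the matched pair, to give (1R,4S)-5-methoxy-4-[5-methoxy-4-(triisopropylsilyloxy)naphthalen-1-yl]-1,2,3,4-tetrahydronaphthalen-1-ol F4, the trans alcohol. Mitsunobu inversion with chloroacetic acid (PPh3, DIAD, THF, 0 °C) would give (1S,4S)-5-methoxy-4-[5-methoxy-4-(triisopropylsilyloxy)naphthalen-1-yl]-1,2,3,4-tetrahydronaphthalen-1-yl chloroacetate F5. Brief methanolysis (K2CO3 catalytic, MeOH, 0 °C), mild enough to spare the aryl silyl ether, would return the cis alcohol 16.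

**Further compounds**

F1 | step 8 | rac-4-bromo-5-methoxy-3,4-dihydronaphthalen-1(2H)-one | COc1cccc2c1C(Br)CCC2=O
F2 | step 8 | [5-methoxy-4-(triisopropylsilyloxy)naphthalen-1-yl]zinc chloride | COc1cccc2c([Zn]Cl)ccc(O[Si](C(C)C)(C(C)C)C(C)C)c12
F3 | step 7 | 2-[5-methoxy-4-(triisopropylsilyloxy)naphthalen-1-yl]-4,4,5,5-tetramethyl-1,3,2-dioxaborolane | COc1cccc2c(B3OC(C)(C)C(C)(C)O3)ccc(O[Si](C(C)C)(C(C)C)C(C)C)c12
F4 | step 9 | (1R,4S)-5-methoxy-4-[5-methoxy-4-(triisopropylsilyloxy)naphthalen-1-yl]-1,2,3,4-tetrahydronaphthalen-1-ol | COc1cccc2c1[C@H](c1ccc(O[Si](C(C)C)(C(C)C)C(C)C)c3c(OC)cccc13)CC[C@H]2O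
F5 | step 9 | (1S,4S)-5-methoxy-4-[5-methoxy-4-(triisopropylsilyloxy)naphthalen-1-yl]-1,2,3,4-tetrahydronaphthalen-1-yl chloroacetate | COc1cccc2c1[C@H](c1ccc(O[Si](C(C)C)(C(C)C)C(C)C)c3c(OC)cccc13)CC[C@@H]2OC(=O)CCl
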